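The constants stand at 110 °C, so each one has to be carried to its flask's temperature before anything else.

| setting | green | grey | red |
|---|---|---|---|
| substrate | 1.2 M | 1.2 M | 1.2 M |
| reagent | 1.20 M | 1.20 M | 1.20 M |
| capture agent | 0.120 M | 0.120 M | 0.120 M |
| temperature | 110 °C | 80 °C | 50 °C |
| time | 4.0 min | 4.0 min | 4.0 min |

    substrate + reagent → open intermediate + released group (k1 = 0.192 L mol⁻¹ s⁻¹, Ea1 = 74.0 kJ mol⁻¹)
    open intermediate ⇌ target (K2 = 0.465, k2 = 0.102 s⁻¹, Ea2 = 105 kJ mol⁻¹, ΔH2 = −35.0 kJ mol⁻¹)
    open intermediate ⇌ isomer of the product (K3 = 3.4, k3 = 0.00240 s⁻¹, Ea3 = 125 kJ mol⁻¹, ΔH3 = −67.0 kJ mol⁻¹)
    substrate + released group → side product A (k4 = 0.181 L mol⁻¹ s⁻¹, Ea4 = 81.0 kJ mol⁻¹)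
    open intermediate + capture agent → trapped intermediate (k5 = 0.151 L mol⁻¹ s⁻¹, Ea5 = 60.0 kJ mol⁻¹)
    substrate + open intermediate → side product B (k6 = 0.0219 L mol⁻¹ s⁻¹, Ea6 = 77.0 kJ mol⁻¹)
    (constants at 110 °C)

- a species is counted by the substrate in it: one side product B counts as two
- the list of constants is for 110 °C, to be carried to other temperatures by the activation energies and enthalpies

1. the flask with the highest share of target in all that became target or isomer of the product or side product A or trapped intermediate or side product B ("all alike" if they lie within 1.5 percentage points) (green / grey / red / all alike)
2. share of target in all that became target or isomer of the product or side product A or trapped intermediate or side product B, green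
3. share of target in all that became target or isomer of the product or side product A or trapped intermediate or side product B, grey
4. share of target in all that became target or isomer of the product or side product A or trapped intermediate or side product B, red

I worked with the fraction of substrate left, not with the amount made. In the first instants the flask held substrate and reagent in equal charges, and the opening step (substrate + reagent → open intermediate + released group (k1 = 0.192 L mol⁻¹ s⁻¹, Ea1 = 74.0 kJ mol⁻¹)) was the one to reckon with. I took κ as its constant times the reagent charge. Counting this step by itself, the fraction left after time t is the inverse of one plus κt. κ came to 13.8 min⁻¹ in green, 1.92 min⁻¹ in grey and 0.185 min⁻¹ in red. At the end of red, that fraction was 57.5%.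

In the middle of the run, open intermediate and released group built up. Released group could then attack substrate, and the pool of open intermediate could leak to target, isomer of the product, trapped intermediate and side product B. What a pool can do depends on how long it has existed, so I defined the open time W: the time a unit of charged substrate has on average spent past the opening step by the end, which is t minus ln(one plus κt) over κ. In red it is 1.01 min, in grey 2.87 min and in green 3.71 min. W ignores the side steps that also consume substrate, so it is a rough clock.

For the end of the run, I multiplied W by each step's forward constant at the flask's temperature, which gives a count of how far that step could get. For the step to target, the count is 22.7 in green, 1.07 in grey and 0.0135 in red. For the step to the isomer, it is 0.534 in green and 0.0148 in grey. In green the target count is far above one, so target has had time to equilibrate with the pool, and the isomer count is large enough for the isomer, with its equilibrium constant of 3.4 against 0.465, to begin draining both. In grey the target count is near one while the isomer count is much smaller, so the step to target has had time to run and little has gone on to the isomer. In red the target count is far below one, and since a small count is itself the fraction converted, target comes to 1.35% of the charge. The counts show how far each step got, but they do not separate green from grey by themselves, so I also carried the equilibrium constant of the step to target to grey: it is 1.18 there against 0.465 in green, which means that at equilibrium more of the pool stands as target in grey. With that and the smaller isomer count I chose grey, as a ranking; this reckoning gives no share for green or grey.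

The forecast chose grey, with 15.8% for green, 37.8% for grey and 9.7% for red, after it “stepped the open-intermediate pool by hand”.

The simulation gives grey, with 16.0% for green, 37.9% for grey and 9.65% for red. Red holds 1.22% of its charge as target against my 1.35%, and 58.7% of its reagent against my 57.5%. The neighbour of red with 0.48 M of substrate keeps the same κ but has 2.50 equiv of reagent, so I treated the opening step as pseudo-first-order. The fraction left is then the exponential of minus κt, 47.7%, and W becomes t minus one minus that fraction, over κ, which is 1.17 min. Target then comes to 1.58% of the charge. That flask ends with 48.9% of its substrate left and 1.37% as target.

The rate constants were set for the occasion; the result is computed.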